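Assumption: the target is treated as the 4'-O-methyl ether of abyssinone V, (2S)-5,7-dihydroxy-4'-methoxy-3',5'-bis(3-methylbut-2-enyl)flavanone (the methyl group is on O4' of ring B, not on C4). Commercial (2S)-isosakuranetin is taken to be enantiomerically pure at C2, to be confirmed by chiral HPLC before use.

## Structural features

The target is a flavanone, a 2,3-dihydrochromen-4-one in which the benzene ring A, a phloroglucinol ring with free hydroxyl groups at C5 and C7, is fused to the dihydropyranone ring C, while C2 of ring C carries the aryl ring B. Ring B is a 4'-methoxyphenyl group with two 3-methylbut-2-enyl (prenyl) chains at C3' and C5', the carbons on either side of the methoxy-bearing C4'. The only stereocentre is C2 (S), which is benzylic, bonded to O1 and β to the C4 carbonyl, and has no stereogenic neighbour. This centre is the fragile point, because base opens ring C by retro-oxa-Michael cleavage of the O1–C2 bond to an achiral 2'-hydroxychalcone and strong acid can ionise the same p-alkoxybenzylic bond; the two trisubstituted alkenes are sensitive to strong acid, halonium sources and oxidants, and ring A with free phenols is a far better nucleophile at C6 and C8 than ring B. The skeleton itself is simple, so the real difficulty is to place two linear prenyl groups on ring B, and only there, without disturbing C2. The key step exploits C3' and C5' of ring B: they are the two positions ortho to the methoxy oxygen (para is taken by C2), they are equivalent by rotation about the C1'–C2 bond, and as aryl iodides they can each be joined to the CH2 terminus of a prenyl unit in one twofold cross-coupling. Taking the prenyl groups away leaves a natural flavanone that already contains rings A, B and C, the 4'-methyl ether and the S centre.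

## Logic of the disconnections

**11 ⇒ 9 (through 10).** In the forward sense the bonds cut are the two acetyl C–O ester bonds on O7 and O5; going backwards, both phenols of ring A are masked. Free phenols make ring A the most nucleophilic site of the molecule and would misdirect the halogenation two steps earlier, whereas the esters switch this reactivity off and can be removed near neutrality. Nothing is gained in skeleton, but 9 reacts in the planned chemistry only on ring B. The forward step must be a deacylation mild enough to keep the O1–C2 bond closed (no chalcone, no loss of the S centre) and to leave both trisubstituted alkenes untouched.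

**9 ⇒ 6 + 2 × 7 (through 8).** The bonds cut are C3'–CH2 and C5'–CH2, between ring B and the two prenyl chains. They are the only carbon–carbon bonds of 11 that 1 does not already contain, they are aryl–allyl bonds of the type that palladium-catalysed cross-coupling forms dependably, and the two sites are equivalent, so one operation makes both. Ten carbons and both alkenes are removed, leaving a precursor that tolerates electrophiles and acid. The forward step must bond the tin-bearing CH2 terminus of 7 to the ring (linear, not reverse prenyl), must run without base so that ring C stays closed and C2 stays S, and must leave the aryl esters and the ketone alone. 6 is kept as the diiodide, so that oxidative addition needs no halide, fluoride or base additive, and as the diacetate, because the same esters that steer the iodination are inert to the catalyst and leave under neutral conditions.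

**6 ⇒ 3 + 2 × 4 (through 5).** The bonds cut are C3'–I and C5'–I. These are the innate sites of electrophilic substitution on ring B (ortho to the methoxy group, para blocked by C2), and introducing halogen first and carbon afterwards leaves the chiral-pool skeleton untouched. The gain is the return to an unhalogenated flavanone. The forward step must choose ring B over ring A twice, the second time on a ring that already carries one iodine, and its acid activator must not ionise the benzylic C2–O1 bond; this is the reason both ring A oxygens are acylated in 3.

**3 ⇒ 1 (through 2).** The bonds cut are the acetyl–O bonds at O7 and O5. 1 is a commercial natural product with all three rings, the 4'-methyl ether and the S centre in place, so no ring, no stereocentre and no skeletal bond other than the two prenyl bonds has to be made. The forward step must acylate completely, including the hydrogen-bonded 5-OH, under conditions too weakly basic to open ring C.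

## Other disconnections considered

**Alternative 1:** The cut is the C4a–C5 bond of ring A, so ring A is built rather than bought, and ring C is closed afterwards at O1–C2.
- Forward key step: the open-chain tri-β-ketoester A2 is treated with Mg(OMe)2 or KOH in methanol. Its C6 carbanion attacks the ester carbonyl C1 (Claisen condensation) and the cyclic triketone enolises to the acylphloroglucinol A1. Desilylation and a Mitsunobu closure with inversion at the R carbinol would then give the S centre of 11.
- In its favour: the closure is biomimetic and ring A appears with its three oxygens and no protecting groups. The stereocentre comes from a reagent-controlled step, so either enantiomer is accessible and optical purity does not depend on a natural source; on this point the alternative is better than the chosen plan. It is also better in that the prenyl groups are placed on the simple aldehyde A3 before ring A exists, so the ring A against ring B selectivity question of step 2 never arises.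
- Against it: A2 carries a silyloxy group β to a ketone and is exposed to methoxide, so E1cB loss of that group would destroy the stereocentre. The poly-β-carbonyl chain can also close in the aldol mode and give the wrong aromatic substitution pattern. A2 needs an enantioselective acetate-type aldol addition to A3, protection and two chain extensions, and A3 would itself be made by a twofold aryl–prenyl cross-coupling, so the palladium chemistry is only moved to the start.
- Comparison: structurally, the alternative spends its key step on a ring that 1 already contains, whereas the chosen step forms exactly the two bonds that 1 lacks. Mechanistically, it relies on polyanion chemistry in strong base against a neutral catalytic cycle. In step economy it needs well over ten steps against four. The two plans are equal in ending with a free phloroglucinol ring without a harsh deprotection.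

**Alternative 2:** The cut is the O1–C8a aryl ether bond of ring C.
- Forward key step: the bromo diol A5 is heated with CuI, 3,4,7,8-tetramethyl-1,10-phenanthroline and Cs2CO3. The hydroxyl on the carbon that becomes C2 displaces bromide on ring A (Ullmann-type C–O coupling, six-membered closure), the C4 hydroxyl cannot compete because it would close a four-membered ring, and the flavan-4-ol A4 results. Oxidation at C4 and removal of the two methoxymethyl ethers would follow.
- In its favour: the C–O bond at the stereocentre is never broken, so the carbinol configuration passes into C2 with retention, and ring C is closed at the alcohol oxidation level, where retro-oxa-Michael opening is impossible. In configurational security this equals the chosen plan, which also never touches C2. Catalyst-based stereocontrol gives either enantiomer, which is better than reliance on the chiral pool, and prenylation at the stage of A3 avoids the two-ring halogenation question, which is also better.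
- Against it: two stereocentres must be set in A5 and one of them (C4) is then erased by oxidation, a stereochemical and redox detour. The flavanone formed after oxidation must survive acidic removal of the acetal protecting groups next to two acid-sensitive prenyl alkenes, whereas the chosen plan ends with a neutral methanolysis. A5 has to be assembled from A3 by an aldol-type union and two stereoselective operations.
- Comparison: the two key steps are equal in being late-transition-metal couplings that tolerate prenyl groups, and neither creates a stereocentre. Structurally, the alternative closes ring C, which 1 already contains. In step economy it needs about nine or ten steps against four.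

**Alternative 3:** The cut is the C4–C4a bond of ring C.
- Forward key step: the acid A7 is converted into its chloride A8, whose acyl carbon is attacked by the ring carbon ortho to the ether oxygen of the bis(triisopropylsilyloxy)phenoxy group (intramolecular Friedel–Crafts acylation, six-membered closure) to give A6. Desilylation would complete 11.
- In its favour: ring C is formed directly at the ketone oxidation level, which equals the chosen plan in needing no redox adjustment. The nucleophilic ring is symmetrical, so its two ortho positions are identical and no regiochemical question arises; in this respect it is better than step 2 of the chosen plan. The union of a phenol with a three-carbon acid is also more convergent on paper, and like the chosen key step it creates no stereocentre.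
- Against it: an acyl chloride and a Lewis or Brønsted acid share the flask with two trisubstituted alkenes, which invites hydrochlorination and cation–olefin side reactions. A8 has an aryloxy leaving group β to the acyl carbon on a benzylic position, so β-elimination or ionisation would erase the stereocentre before the ring closes. The acylation has to take place next to a bulky silyloxy group. A7 requires an enantioselective construction of a benzylic aryl ether at an electron-rich carbinol, which tends towards partial ionisation. A basic fluoride desilylation at the end would again threaten ring C.
- Comparison: mechanistically this is electrophilic aromatic substitution under acid, the conditions least compatible with the prenyl groups and the benzylic ether, against a neutral palladium cycle. In step economy it needs about eight steps against four.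

Key step: step 3

## Route

Step 1
Reactants: 1 (2S)-isosakuranetin [(2S)-5,7-dihydroxy-4'-methoxyflavanone]
Product: 3 (2S)-5,7-diacetoxy-4'-methoxyflavanone, via 7-O-acetylisosakuranetin 2 (not isolated)
Conditions: Ac2O (4 equiv), pyridine, DMAP (cat.), 0 °C to rt
Reagents that add atoms: acetic anhydride, CC(=O)OC(C)=O
Why: Pyridine/DMAP-promoted O-acetylation of phenols (nucleophilic acyl transfer): the free 7-OH reacts first to give 2 and the hydrogen-bonded 5-OH follows under DMAP catalysis. The medium is weakly basic and cold, so E1cB opening of ring C is not expected and C2 keeps the S configuration of 1; no stereocentre is formed.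

Step 2
Reactants: 3 (2S)-5,7-diacetoxy-4'-methoxyflavanone; 4 N-iodosuccinimide
Product: 6 (2S)-5,7-diacetoxy-3',5'-diiodo-4'-methoxyflavanone, via the 3'-monoiodide 5 (not isolated)
Conditions: NIS (2.3 equiv), CF3CO2H, CH3CN, 0 °C to rt, dark; aq. Na2S2O3 work-up
Reagents that add atoms: N-iodosuccinimide (compound 4), O=C1CCC(=O)N1I
Why: Electrophilic aromatic iodination (SEAr) with NIS activated by protonation with CF3CO2H: on ring B the methoxy group directs to C3' and C5' because the para position is occupied by C2, and the second iodination follows the first on the same ring through 5. Ring A should lag because both of its phenol oxygens are acylated, O1 is tied up as a vinylogous ester with the acid-coordinated C4 carbonyl, and C6 and C8 are each flanked by two oxygen substituents; C2 takes no part.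

Step 3
Reactants: 6 (2S)-5,7-diacetoxy-3',5'-diiodo-4'-methoxyflavanone; 7 tributyl(3-methylbut-2-enyl)stannane
Product: 9 (2S)-5,7-diacetoxy-4'-methoxy-3',5'-bis(3-methylbut-2-enyl)flavanone, via the 3'-iodo-5'-prenyl monoadduct 8 (not isolated)
Conditions: 7 (3 equiv), Pd(PPh3)4 (10 mol %), toluene (degassed), 100 °C, Ar, dark; filtration through KF/silica
Reagents that add atoms: tributyl(3-methylbut-2-enyl)stannane (compound 7), CCCC[Sn](CCCC)(CCCC)CC=C(C)C
Why: Twofold Migita–Kosugi–Stille cross-coupling, whose closest known reaction type is the coupling of aryl halides with prenyltributylstannane to give linear prenylarenes. Each C–I bond of 6 adds oxidatively to zerovalent palladium to give an arylpalladium iodide (divalent palladium), which aryl iodides do without added halide, fluoride or base. Transmetalation from tin then delivers the allyl unit, and whichever terminus reaches the metal first, the σ-allyl forms interconvert through the π-allyl complex. Reductive elimination forms the aryl–carbon bond at the unhindered CH2 terminus and not at the CMe2 terminus, which secures the linear 3-methylbut-2-enyl group over the reverse-prenyl isomer, and the ortho methoxy group adds to this steric bias. The two iodides are equivalent by rotation of ring B, so the cycle runs twice, through 8. No ring is closed and no stereocentre is formed. Only the C–I bonds are expected to react, since aryl acetates and the ketone do not add to the catalyst, and the neutral, aprotic, amine-free medium gives ring C no path to the chalcone, so C2 keeps the S configuration.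

Step 4
Reactants: 9 (2S)-5,7-diacetoxy-4'-methoxy-3',5'-bis(3-methylbut-2-enyl)flavanone
Product: 11 (2S)-5,7-dihydroxy-4'-methoxy-3',5'-bis(3-methylbut-2-enyl)flavanone (target), via the 5-monoacetate 10 (not isolated)
Conditions: NH4OAc (excess), MeOH/H2O, rt to 40 °C
Reagents that add atoms: none
Why: NH4OAc-promoted methanolysis of aryl acetates (acyl transfer to methanol near neutral pH): the 7-acetate, a vinylogous anhydride, should leave first to give 10, followed by the 5-acetate, whose phenol is stabilised by the hydrogen bond to the C4 carbonyl. No strong base is present, so ring C should stay closed and C2 stay S, and the prenyl alkenes are inert to the medium.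

## Compound list

1 | (2S)-isosakuranetin, (2S)-5,7-dihydroxy-4'-methoxyflavanone | COc1ccc([C@@H]2CC(=O)c3c(O)cc(O)cc3O2)cc1 | starting material
2 | (2S)-7-acetoxy-5-hydroxy-4'-methoxyflavanone (7-O-acetylisosakuranetin) | COc1ccc([C@@H]2CC(=O)c3c(O)cc(OC(C)=O)cc3O2)cc1 | intermediate
3 | (2S)-5,7-diacetoxy-4'-methoxyflavanone | COc1ccc([C@@H]2CC(=O)c3c(OC(C)=O)cc(OC(C)=O)cc3O2)cc1 | intermediate
4 | N-iodosuccinimide | O=C1CCC(=O)N1I | starting material
5 | (2S)-5,7-diacetoxy-3'-iodo-4'-methoxyflavanone | COc1ccc([C@@H]2CC(=O)c3c(OC(C)=O)cc(OC(C)=O)cc3O2)cc1I | intermediate
6 | (2S)-5,7-diacetoxy-3',5'-diiodo-4'-methoxyflavanone | COc1c(I)cc([C@@H]2CC(=O)c3c(OC(C)=O)cc(OC(C)=O)cc3O2)cc1I | intermediate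
7 | tributyl(3-methylbut-2-enyl)stannane | CCCC[Sn](CCCC)(CCCC)CC=C(C)C | starting material
8 | (2S)-5,7-diacetoxy-3'-iodo-4'-methoxy-5'-(3-methylbut-2-enyl)flavanone | COc1c(CC=C(C)C)cc([C@@H]2CC(=O)c3c(OC(C)=O)cc(OC(C)=O)cc3O2)cc1I | intermediate
9 | (2S)-5,7-diacetoxy-4'-methoxy-3',5'-bis(3-methylbut-2-enyl)flavanone | COc1c(CC=C(C)C)cc([C@@H]2CC(=O)c3c(OC(C)=O)cc(OC(C)=O)cc3O2)cc1CC=C(C)C | intermediate
10 | (2S)-5-acetoxy-7-hydroxy-4'-methoxy-3',5'-bis(3-methylbut-2-enyl)flavanone | COc1c(CC=C(C)C)cc([C@@H]2CC(=O)c3c(OC(C)=O)cc(O)cc3O2)cc1CC=C(C)C | intermediate
11 | (2S)-5,7-dihydroxy-4'-methoxy-3',5'-bis(3-methylbut-2-enyl)flavanone | COc1c(CC=C(C)C)cc([C@@H]2CC(=O)c3c(O)cc(O)cc3O2)cc1CC=C(C)C | target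

## Step count and least certain steps

Total step count: 4. Longest linear sequence: 4 steps (1 → 3 → 6 → 9 → 11). The S centre at C2 comes from 1 and is carried through every step unchanged.

**Step 3 (key step).**
- What may go wrong: partial loss of regiocontrol in the reductive elimination (bond formation at the dimethyl-substituted allyl terminus at one or both positions); stalling after the first coupling, at the more hindered and more electron-rich 8; protodeiodination; or palladium-hydride migration of a new double bond into conjugation with ring B.
- Fallback: from 6, the same Stille coupling is run with allyltributylstannane (Pd(PPh3)4, toluene, 100 °C), whose allyl group is symmetrical so that no regiochemical question exists. This should give (2S)-5,7-diacetoxy-4'-methoxy-3',5'-di(prop-2-enyl)flavanone F2. Twofold olefin cross-metathesis of F2 with excess 2-methyl-2-butene (second-generation Grubbs catalyst, RuCl2(=CHPh)(PCy3)(H2IMes), CH2Cl2, 40 °C) then turns each allyl into a prenyl group and rejoins the route at 9.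

**Step 2.**
- What may go wrong: once the first iodine has deactivated ring B, competing iodination of ring A at C8 or C6, or stalling at 5; iodination at C3 through the enol; and, early in the reaction, acid-induced ionisation of the p-methoxybenzylic C2–O1 bond with erosion of the configuration.
- Fallback: from 3, the regiochemistry is put under steric instead of electronic control. Iridium-catalysed C–H borylation ([Ir(OMe)(cod)]2, 4,4'-di-tert-butyl-2,2'-bipyridine, B2pin2, THF, 80 °C) should reach only the ring B C–H bonds next to the small methoxy group, because both ring A C–H bonds are flanked on both sides and C2'/C6' sit next to the branched C2 substituent. This should give (2S)-5,7-diacetoxy-4'-methoxy-3',5'-bis(4,4,5,5-tetramethyl-1,3,2-dioxaborolan-2-yl)flavanone F1. Ipso-iododeboronation of F1 (NaI, TsNClNa (chloramine-T), aqueous THF, rt) returns to the route at 6.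

**Step 4.**
- What may go wrong: base-assisted retro-oxa-Michael opening of ring C during the deacylation, with erosion of the C2 configuration; or stalling at 10 because the 5-acetate is shielded by the peri carbonyl, so that forcing then endangers C2.
- Fallback: the last two operations are exchanged, so that the deprotection is done under acid catalysis on a compound without alkenes, where the E1cB path is closed. From 6, acid-catalysed methanolysis (HCl in MeOH, rt to 40 °C) should give (2S)-5,7-dihydroxy-3',5'-diiodo-4'-methoxyflavanone F3, whose twisted, iodine-flanked anisole ring stabilises a C2 cation poorly. The base-free Stille coupling of F3 with 7 (Pd(PPh3)4, 1,4-dioxane, 100 °C), which tolerates free phenols, then comes back to the route at 11.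

## Further compounds

F1 | step 2 | (2S)-5,7-diacetoxy-4'-methoxy-3',5'-bis(4,4,5,5-tetramethyl-1,3,2-dioxaborolan-2-yl)flavanone | COc1c(B2OC(C)(C)C(C)(C)O2)cc([C@@H]2CC(=O)c3c(OC(C)=O)cc(OC(C)=O)cc3O2)cc1B1OC(C)(C)C(C)(C)O1
F2 | step 3 | (2S)-5,7-diacetoxy-4'-methoxy-3',5'-di(prop-2-enyl)flavanone | COc1c(CC=C)cc([C@@H]2CC(=O)c3c(OC(C)=O)cc(OC(C)=O)cc3O2)cc1CC=C
F3 | step 4 | (2S)-5,7-dihydroxy-3',5'-diiodo-4'-methoxyflavanone | COc1c(I)cc([C@@H]2CC(=O)c3c(O)cc(O)cc3O2)cc1I
A1 | alternative 1 | (3R)-3-(tert-butyldimethylsilyloxy)-3-[4-methoxy-3,5-bis(3-methylbut-2-enyl)phenyl]-1-(2,4,6-trihydroxyphenyl)propan-1-one | O=C(C[C@@H](O[Si](C)(C)C(C)(C)C)c1cc(CC=C(C)C)c(OC)c(CC=C(C)C)c1)c1c(O)cc(O)cc1O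
A2 | alternative 1 | methyl (9R)-9-(tert-butyldimethylsilyloxy)-9-[4-methoxy-3,5-bis(3-methylbut-2-enyl)phenyl]-3,5,7-trioxononanoate | COC(=O)CC(=O)CC(=O)CC(=O)C[C@@H](O[Si](C)(C)C(C)(C)C)c1cc(CC=C(C)C)c(OC)c(CC=C(C)C)c1
A3 | alternative 1 | 4-methoxy-3,5-bis(3-methylbut-2-enyl)benzaldehyde | COc1c(CC=C(C)C)cc(C=O)cc1CC=C(C)C
A4 | alternative 2 | (2S,4S)-5,7-bis(methoxymethoxy)-4'-methoxy-3',5'-bis(3-methylbut-2-enyl)flavan-4-ol | O[C@H]1C[C@@H](c2cc(CC=C(C)C)c(OC)c(CC=C(C)C)c2)Oc2cc(OCOC)cc(OCOC)c12
A5 | alternative 2 | (1S,3S)-1-[2-bromo-4,6-bis(methoxymethoxy)phenyl]-3-[4-methoxy-3,5-bis(3-methylbut-2-enyl)phenyl]propane-1,3-diol | O[C@@H](C[C@H](O)c1cc(CC=C(C)C)c(OC)c(CC=C(C)C)c1)c1c(Br)cc(OCOC)cc1OCOC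
A6 | alternative 3 | (2S)-5,7-bis(triisopropylsilyloxy)-4'-methoxy-3',5'-bis(3-methylbut-2-enyl)flavanone | O=C1C[C@@H](c2cc(CC=C(C)C)c(OC)c(CC=C(C)C)c2)Oc2cc(O[Si](C(C)C)(C(C)C)C(C)C)cc(O[Si](C(C)C)(C(C)C)C(C)C)c12
A7 | alternative 3 | (3S)-3-[3,5-bis(triisopropylsilyloxy)phenoxy]-3-[4-methoxy-3,5-bis(3-methylbut-2-enyl)phenyl]propanoic acid | OC(=O)C[C@@H](c1cc(CC=C(C)C)c(OC)c(CC=C(C)C)c1)Oc1cc(O[Si](C(C)C)(C(C)C)C(C)C)cc(O[Si](C(C)C)(C(C)C)C(C)C)c1
A8 | alternative 3 | (3S)-3-[3,5-bis(triisopropylsilyloxy)phenoxy]-3-[4-methoxy-3,5-bis(3-methylbut-2-enyl)phenyl]propanoyl chloride | ClC(=O)C[C@@H](c1cc(CC=C(C)C)c(OC)c(CC=C(C)C)c1)Oc1cc(O[Si](C(C)C)(C(C)C)C(C)C)cc(O[Si](C(C)C)(C(C)C)C(C)C)c1
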